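**Plan** (carotenoid numbering)

- Retrosynthesis: the C6–C7 bond between ring β and the chain is cut first, then C11=C12 and C11'=C12' on either side of a C10 trienedial, then the vinyl carbinol of the ring ε side chain and the two ester C–O bonds.
- Forward: (R)-α-ionone is taken to the ring ε C15 phosphonium salt that already carries the myristate. Wittig reaction with the C10 dialdehyde gives a C25 aldehyde, and olefination with a C5 iodo-dienyl phosphonate gives the C31 polyenyl iodide. This is joined last to the ring β unit; both rings are bought, none is built.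
- Enabling feature: C6 of ring β lies between the quaternary C1 (gem-dimethyl, no hydrogen) and C5 (one hydrogen, one methyl). A carbene at C6, made from the C6 ketone, that takes the polyenyl group from palladium can only lose the C5 hydrogen. One event therefore makes the C6–C7 bond and puts the tetrasubstituted C5=C6 double bond in place.
- Stereochemistry: C3 comes from (4R,6R)-actinol and C6' from (R)-α-ionone. C3' is set by a catalyst-controlled CBS reduction. The E alkenes come from hydrozirconation, HWE olefination, Wittig reaction with equilibration, and retention in the coupling.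

Key step: step 13

Assumption: (R)-α-ionone and (4R,6R)-actinol are taken as purchasable in enantiopure form; all polyene steps are run under argon in dim light.

**Step 1**
Reactants: 1 (R)-α-ionone
Product: 2 (R)-3-oxo-α-ionone
Conditions: t-BuOOH (in decane), Cr(CO)6 (cat.), MeCN, reflux
Reagents that add atoms: tert-butyl hydroperoxide, CC(C)(C)OO
Why: Chromium-catalysed radical-chain allylic oxidation with t-BuOOH should attack the ring CH2 next to the trisubstituted C=C, because the doubly allylic C–H at the stereocentre is shielded by the gem-dimethyl and ring-methyl groups, and the neutral medium should leave that stereocentre untouched.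

**Step 2**
Reactants: 2 (R)-3-oxo-α-ionone
Product: 3 (4R)-4-[(1E)-3-hydroxy-3-methylpenta-1,4-dien-1-yl]-3,5,5-trimethylcyclohex-2-en-1-one (both carbinol epimers)
Conditions: CH2=CHMgBr (1.1 equiv), LaCl3·2LiCl, THF, −78 °C; aq. NH4Cl
Reagents that add atoms: vinylmagnesium bromide, C=C[Mg]Br
Why: Lanthanum-mediated Grignard 1,2-addition should go to the unhindered acyclic methyl ketone in preference to the β,β-disubstituted ring enone flanked by a neopentyl CH2, the low basicity of the reagent limits enolisation, and the new carbinol centre is erased in step 5.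

**Step 3**
Reactants: 3 keto carbinol
Product: 4 (1R,4R)-4-[(1E)-3-hydroxy-3-methylpenta-1,4-dien-1-yl]-3,5,5-trimethylcyclohex-2-en-1-ol
Conditions: (S)-2-methyl-CBS-oxazaborolidine (0.5 equiv), catecholborane (2.5 equiv), toluene, −78 °C
Reagents that add atoms: none
Why: Corey–Bakshi–Shibata reduction, in which the oxazaborolidine binds the ring enone with its C=C side as the large group and delivers hydride to the face that gives the (1R)-allylic alcohol trans to the side chain (catalyst control, the same sense as acetophenone to (R)-1-phenylethanol), while catecholborane at −78 °C reduces 1,2 and should not hydroborate the alkenes.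

**Step 4**
Reactants: 4 (1R,4R)-diol; 5 tetradecanoyl chloride
Product: 6 (1R,4R)-4-[(1E)-3-hydroxy-3-methylpenta-1,4-dien-1-yl]-3,5,5-trimethylcyclohex-2-en-1-yl tetradecanoate
Conditions: pyridine, DMAP (cat.), CH2Cl2, 0 °C
Reagents that add atoms: none
Why: DMAP-catalysed O-acylation of the secondary allylic alcohol proceeds with retention at carbon, and the tertiary carbinol is too hindered to be acylated at 0 °C.

**Step 5**
Reactants: 6 myristate carbinol
Product: 7 {(2E,4E)-3-methyl-5-[(1R,4R)-2,6,6-trimethyl-4-(tetradecanoyloxy)cyclohex-2-en-1-yl]penta-2,4-dien-1-yl}triphenylphosphonium bromide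
Conditions: PPh3·HBr, CH2Cl2, 0 °C to rt
Reagents that add atoms: triphenylphosphonium bromide, [Br-].c1ccc(cc1)[PH+](c1ccccc1)c1ccccc1
Why: Acid-promoted ionisation of the tertiary bis-allylic alcohol and capture of the allyl cation by PPh3 at the primary terminus (allylic transposition, the standard way from vinyl carbinols to polyenyl phosphonium salts) should give the conjugated salt, and the ring oxygen, being an ester, is protected from the acid epimerisation that the free allylic alcohol undergoes.

**Step 6**
Reactants: 7 ring ε C15 phosphonium bromide; 8 (2E,4E,6E)-2,7-dimethylocta-2,4,6-trienedial (2.5 equiv)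
Product: 10 (3R,6R)-3-(tetradecanoyloxy)-12'-apo-ε-caroten-12'-al (all-E C25 aldehyde), via phosphorus ylide 9 (not isolated)
Conditions: 1,2-epoxybutane/CH2Cl2, reflux; then I2 (cat.), CH2Cl2, rt
Reagents that add atoms: none
Why: Wittig olefination under neutral conditions, where the epoxide scavenges HBr and releases the ylide slowly so that the esters see no alkoxide; the excess of symmetrical dialdehyde and the lower reactivity of the longer-conjugated product favour mono-olefination, and iodine-catalysed equilibration should convert Z isomers at the new C11'=C12' bond into the all-E aldehyde.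

**Step 7**
Reactants: 11 (2E)-3-methylpent-2-en-4-yn-1-ol
Product: 13 (2E,4E)-5-iodo-3-methylpenta-2,4-dien-1-ol, via alkenylzirconocene 12 (not isolated)
Conditions: Cp2Zr(H)Cl (2.2 equiv), THF, 0 °C to rt; then I2, 0 °C
Reagents that add atoms: iodine, II
Why: Hydrozirconation–iodination, in which syn addition of Zr–H to the terminal alkyne with zirconium on the terminal carbon and iodinolysis with retention give the (E)-alkenyl iodide, the first equivalent of reagent being consumed by the hydroxyl group.

**Step 8**
Reactants: 13 iodo-dienol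
Product: 14 (1E,3E)-5-bromo-1-iodo-3-methylpenta-1,3-diene
Conditions: PBr3 (0.4 equiv), Et2O, 0 °C
Reagents that add atoms: phosphorus tribromide, BrP(Br)Br
Why: Bromide displaces the activated primary allylic alcohol (PBr3 bromination) at 0 °C, the conjugated primary bromide being the stable regioisomer.

**Step 9**
Reactants: 14 allylic bromide
Product: 15 diethyl [(2E,4E)-5-iodo-3-methylpenta-2,4-dien-1-yl]phosphonate
Conditions: P(OEt)3 (neat), 90 °C
Reagents that add atoms: triethyl phosphite, CCOP(OCC)OCC
Why: Michaelis–Arbuzov reaction of the primary allylic bromide, in which the alkenyl iodide does not react with a phosphite without a metal catalyst.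

**Step 10**
Reactants: 10 C25 aldehyde; 15 iodo-dienyl phosphonate
Product: 17 (1R,4R)-4-[(1E,3E,5E,7E,9E,11E,13E,15E,17E)-18-iodo-3,7,12,16-tetramethyloctadeca-1,3,5,7,9,11,13,15,17-nonaen-1-yl]-3,5,5-trimethylcyclohex-2-en-1-yl tetradecanoate (all-E C31 iodide), via sodium phosphonate carbanion 16 (not isolated)
Conditions: 15, NaN(SiMe3)2, THF, −78 °C; then 10, −78 to 0 °C
Reagents that add atoms: none
Why: Horner–Wadsworth–Emmons olefination with an allylic phosphonate anion should give the (E)-alkene at C11=C12, and the preformed soft anion adds to the aldehyde much faster than it attacks the hindered secondary ester at −78 °C.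

**Step 11**
Reactants: 18 (4R,6R)-4-hydroxy-2,2,6-trimethylcyclohexan-1-one (actinol); 19 hexadecanoyl chloride
Product: 20 (1R,3R)-3,5,5-trimethyl-4-oxocyclohexyl hexadecanoate
Conditions: pyridine, DMAP (cat.), CH2Cl2, 0 °C to rt
Reagents that add atoms: none
Why: DMAP-catalysed acylation of the secondary alcohol proceeds with retention, and the hindered ketone is inert.

**Step 12**
Reactants: 20 keto palmitate
Product: 21 (1R,3R)-3,5,5-trimethyl-4-{2-[2-(trifluoromethyl)benzenesulfonyl]hydrazinylidene}cyclohexyl hexadecanoate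
Conditions: 2-(CF3)C6H4SO2NHNH2, PPTS (cat.), 4 Å sieves, THF, 50 °C
Reagents that add atoms: 2-(trifluoromethyl)benzenesulfonohydrazide, NNS(=O)(=O)c1ccccc1C(F)(F)F
Why: Acid-catalysed hydrazone formation, a condensation that 2,2,6-trisubstituted cyclohexanones undergo with arenesulfonyl hydrazides, and epimerisation at the methyl-bearing α-carbon does not matter because that centre becomes sp2 in step 13.

**Step 13**
Reactants: 17 all-E C31 iodide; 21 sulfonylhydrazone (1.8 equiv, added in portions)
Product: 23 (3R,3'R,6'R)-β,ε-carotene-3,3'-diol 3-hexadecanoate 3'-tetradecanoate, via diazoalkane 22 (not isolated)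
Conditions: Pd2(dba)3 (5 mol %), XPhos (20 mol %), Cs2CO3 (3 equiv), 1,4-dioxane, 60 °C, dark
Reagents that add atoms: none
Why: Barluenga-type palladium-catalysed carbene cross-coupling of a ketone N-sulfonylhydrazone with an alkenyl halide: zerovalent palladium inserts into the C–I bond of 17 with retention of the E geometry, carbonate-induced loss of sulfinate from 21 gives diazoalkane 22, this transfers its carbon to palladium with loss of N2, and migratory insertion of the polyenyl group onto the carbene carbon forms the C6–C7 bond as an η3-allylpalladium species. Syn β-hydride elimination then installs the ring alkene, and its position is unambiguous because C1 is quaternary and C7 is sp2, so the only β-hydrogen is the one on C5, which gives the tetrasubstituted C5=C6 bond in conjugation with the chain. No ring is closed and no stereocentre is created; the C7=C8 bond should stay E because the iodide enters as the E isomer and the syn-allyl form is strongly favoured next to the gem-dimethyl ring carbon. The step needs chemoselectivity for C–I over the allylic myristate of ring ε and over both esters, which the fast oxidative addition of an alkenyl iodide, the non-nucleophilic carbonate base and the low decomposition temperature of the 2-(trifluoromethyl)benzenesulfonyl hydrazone are chosen to secure. The methyl-bearing stereocentre of 21 is destroyed, while C3, C3' and C6' are not touched.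

**Compound list**

1 | (R)-α-ionone, (3E)-4-[(1R)-2,6,6-trimethylcyclohex-2-en-1-yl]but-3-en-2-one | CC(=O)/C=C/[C@H]1C(C)=CCCC1(C)C | starting material
2 | (R)-3-oxo-α-ionone, (4R)-3,5,5-trimethyl-4-[(1E)-3-oxobut-1-en-1-yl]cyclohex-2-en-1-one | CC(=O)/C=C/[C@H]1C(C)=CC(=O)CC1(C)C | intermediate
3 | (4R)-4-[(1E)-3-hydroxy-3-methylpenta-1,4-dien-1-yl]-3,5,5-trimethylcyclohex-2-en-1-one, both epimers at the tertiary carbinol | C=CC(C)(O)/C=C/[C@H]1C(C)=CC(=O)CC1(C)C | intermediate
4 | (1R,4R)-4-[(1E)-3-hydroxy-3-methylpenta-1,4-dien-1-yl]-3,5,5-trimethylcyclohex-2-en-1-ol | C=CC(C)(O)/C=C/[C@H]1C(C)=C[C@H](O)CC1(C)C | intermediate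
5 | tetradecanoyl chloride (myristoyl chloride) | ClC(=O)CCCCCCCCCCCCC | starting material
6 | (1R,4R)-4-[(1E)-3-hydroxy-3-methylpenta-1,4-dien-1-yl]-3,5,5-trimethylcyclohex-2-en-1-yl tetradecanoate | C=CC(C)(O)/C=C/[C@H]1C(C)=C[C@H](OC(=O)CCCCCCCCCCCCC)CC1(C)C | intermediate
7 | {(2E,4E)-3-methyl-5-[(1R,4R)-2,6,6-trimethyl-4-(tetradecanoyloxy)cyclohex-2-en-1-yl]penta-2,4-dien-1-yl}triphenylphosphonium bromide | [Br-].c1ccc(cc1)[P+](c1ccccc1)(c1ccccc1)C/C=C(C)/C=C/[C@H]1C(C)=C[C@H](OC(=O)CCCCCCCCCCCCC)CC1(C)C | intermediate
8 | (2E,4E,6E)-2,7-dimethylocta-2,4,6-trienedial (C10 dialdehyde) | O=C/C(C)=C/C=C/C=C(C)/C=O | starting material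
9 | phosphorus ylide of 7 | c1ccc(cc1)P(c1ccccc1)(c1ccccc1)=C/C=C(C)/C=C/[C@H]1C(C)=C[C@H](OC(=O)CCCCCCCCCCCCC)CC1(C)C | intermediate
10 | (3R,6R)-3-(tetradecanoyloxy)-12'-apo-ε-caroten-12'-al, i.e. (2E,4E,6E,8E,10E,12E)-2,7,11-trimethyl-13-[(1R,4R)-2,6,6-trimethyl-4-(tetradecanoyloxy)cyclohex-2-en-1-yl]trideca-2,4,6,8,10,12-hexaenal | O=C/C(C)=C/C=C/C=C(C)/C=C/C=C(C)/C=C/[C@H]1C(C)=C[C@H](OC(=O)CCCCCCCCCCCCC)CC1(C)C | intermediate
11 | (2E)-3-methylpent-2-en-4-yn-1-ol | C#C/C(C)=C/CO | starting material
12 | (1E,3E)-dienylzirconocene chloride carrying the zirconocene alkoxide of the hydroxyl group | Cl[Zr](C1C=CC=C1)(C1C=CC=C1)/C=C/C(C)=C/CO[Zr](Cl)(C1C=CC=C1)C1C=CC=C1 | intermediate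
13 | (2E,4E)-5-iodo-3-methylpenta-2,4-dien-1-ol | OC/C=C(C)/C=C/I | intermediate
14 | (1E,3E)-5-bromo-1-iodo-3-methylpenta-1,3-diene | BrC/C=C(C)/C=C/I | intermediate
15 | diethyl [(2E,4E)-5-iodo-3-methylpenta-2,4-dien-1-yl]phosphonate | CCOP(=O)(OCC)C/C=C(C)/C=C/I | intermediate
16 | sodium salt of the α-carbanion of 15 | [Na+].CCOP(=O)(OCC)[CH-]/C=C(C)/C=C/I | intermediate
17 | (1R,4R)-4-[(1E,3E,5E,7E,9E,11E,13E,15E,17E)-18-iodo-3,7,12,16-tetramethyloctadeca-1,3,5,7,9,11,13,15,17-nonaen-1-yl]-3,5,5-trimethylcyclohex-2-en-1-yl tetradecanoate (all-E C31 iodide) | I/C=C/C(C)=C/C=C/C(C)=C/C=C/C=C(C)/C=C/C=C(C)/C=C/[C@H]1C(C)=C[C@H](OC(=O)CCCCCCCCCCCCC)CC1(C)C | intermediate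
18 | (4R,6R)-4-hydroxy-2,2,6-trimethylcyclohexan-1-one (actinol) | O[C@@H]1C[C@@H](C)C(=O)C(C)(C)C1 | starting material
19 | hexadecanoyl chloride (palmitoyl chloride) | CCCCCCCCCCCCCCCC(=O)Cl | starting material
20 | (1R,3R)-3,5,5-trimethyl-4-oxocyclohexyl hexadecanoate | CCCCCCCCCCCCCCCC(=O)O[C@@H]1C[C@@H](C)C(=O)C(C)(C)C1 | intermediate
21 | (1R,3R)-3,5,5-trimethyl-4-{2-[2-(trifluoromethyl)benzenesulfonyl]hydrazinylidene}cyclohexyl hexadecanoate | CCCCCCCCCCCCCCCC(=O)O[C@@H]1C[C@@H](C)C(=NNS(=O)(=O)c2ccccc2C(F)(F)F)C(C)(C)C1 | intermediate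
22 | (1R,3R)-4-diazo-3,5,5-trimethylcyclohexyl hexadecanoate | CCCCCCCCCCCCCCCC(=O)O[C@@H]1C[C@@H](C)C(=[N+]=[N-])C(C)(C)C1 | intermediate
23 | (3R,3'R,6'R)-β,ε-carotene-3,3'-diol 3-hexadecanoate 3'-tetradecanoate (all-E; lutein 3-palmitate 3'-myristate) | CCCCCCCCCCCCCCCC(=O)O[C@@H]1CC(C)=C(/C=C/C(C)=C/C=C/C(C)=C/C=C/C=C(C)/C=C/C=C(C)/C=C/[C@H]2C(C)=C[C@H](OC(=O)CCCCCCCCCCCCC)CC2(C)C)C(C)(C)C1 | target

**Count and risks**

Total step count: 13. Longest linear sequence: 8 steps (steps 1 to 6, 10 and 13).

Steps most likely to fail: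

1. Step 13. Capture of the very hindered diazoalkane by the alkenylpalladium species may be slower than its decomposition by 1,2-hydrogen shift or azine formation, and zerovalent palladium may ionise the allylic myristate of ring ε on prolonged heating. The fallback sets out from 20 and 17 and comes back at 23. Ketone 20 can enolise only toward the methyl-bearing carbon, so Tf2O with 2,6-di-tert-butyl-4-methylpyridine in CH2Cl2 should give the single enol triflate (4R)-4-(hexadecanoyloxy)-2,6,6-trimethylcyclohex-1-en-1-yl trifluoromethanesulfonate F1. Iodide 17 is stannylated with Me3SnSnMe3 and Pd(PPh3)4 (cat.) in THF to the all-E C31 trimethylstannane F2. Stille coupling of F1 with F2 (Pd2(dba)3, AsPh3, LiCl, NMP, 50 °C), a pairing established for 2,6,6-trimethylcyclohexenyl triflates and polyenylstannanes, should then give 23.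

2. Step 2. Discrimination between the two enone carbonyls may be incomplete, and the organometallic may enolise the diketone toward the doubly allylic ring carbon and erode its configuration. The fallback sets out from 1 and comes back at 3. Vinylmagnesium bromide is added to the single ketone of 1 (THF, −20 °C) to give (1E)-3-methyl-1-[(1R)-2,6,6-trimethylcyclohex-2-en-1-yl]penta-1,4-dien-3-ol F3. Its ring allylic CH2 is then oxidised with t-BuOOH and CuBr (cat.) in MeCN at 50 °C, a chromate-free system that should not transpose the tertiary allylic alcohol, to give 3.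

3. Step 3. Facial selectivity may be poor if the bias of the substituted ring opposes the catalyst or if the neopentyl CH2 side is not read as the small group. The fallback sets out from 3 and comes back at 6. Luche reduction (NaBH4, CeCl3·7H2O, MeOH, −78 °C) gives both ring carbinol epimers, which are diastereomers and separable. The trans epimer is 4 and goes on through step 4. The cis epimer, (1S,4R)-4-[(1E)-3-hydroxy-3-methylpenta-1,4-dien-1-yl]-3,5,5-trimethylcyclohex-2-en-1-ol F4, is esterified with tetradecanoic acid under Mitsunobu conditions (PPh3, DIAD, THF, 0 °C), which should invert the secondary centre and give 6.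

**Further compounds**

F1 | step 13 | (4R)-4-(hexadecanoyloxy)-2,6,6-trimethylcyclohex-1-en-1-yl trifluoromethanesulfonate | CCCCCCCCCCCCCCCC(=O)O[C@@H]1CC(C)=C(OS(=O)(=O)C(F)(F)F)C(C)(C)C1
F2 | step 13 | (1R,4R)-3,5,5-trimethyl-4-[(1E,3E,5E,7E,9E,11E,13E,15E,17E)-3,7,12,16-tetramethyl-18-(trimethylstannyl)octadeca-1,3,5,7,9,11,13,15,17-nonaen-1-yl]cyclohex-2-en-1-yl tetradecanoate | C[Sn](C)(C)/C=C/C(C)=C/C=C/C(C)=C/C=C/C=C(C)/C=C/C=C(C)/C=C/[C@H]1C(C)=C[C@H](OC(=O)CCCCCCCCCCCCC)CC1(C)C
F3 | step 2 | (1E)-3-methyl-1-[(1R)-2,6,6-trimethylcyclohex-2-en-1-yl]penta-1,4-dien-3-ol | C=CC(C)(O)/C=C/[C@H]1C(C)=CCCC1(C)C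
F4 | step 3 | (1S,4R)-4-[(1E)-3-hydroxy-3-methylpenta-1,4-dien-1-yl]-3,5,5-trimethylcyclohex-2-en-1-ol | C=CC(C)(O)/C=C/[C@H]1C(C)=C[C@@H](O)CC1(C)C
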